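**Plan**

- Retrosynthesis: the upper and then the lower C4–C6 interflavan bond are cut, each to a flavan-4-yl cation and a ring A nucleophile whose C8 carries a bromine cap. The lower unit is (+)-catechin and the upper unit (−)-epicatechin.
- Ring C of the middle unit is taken back to its 4-ketone (flavanonol) and contracted by a retro α-ketol shift to a 3-hydroxy-2,3-dihydrobenzofuran-3-carbaldehyde. The dihydrofuran C2–C3 bond is then cut to an aryldiazoacetate, whose carbene inserts into an O-benzyl CH2 group that becomes C2 and ring B.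
- Forward order: ring A tris-ether → keto ester → diazo ester → five-membered dihydrofuran → 3-hydroxylation → aldehyde → ring expansion to six-membered ring C → C4 reduction → C8 bromination → 4α→6 union with the lower unit → 4β→6 union with the upper unit → hydrogenolysis.
- Stereochemistry: the lower and upper units come from the chiral pool. C2 of the middle unit comes from the Rh2(PTTL)4-catalysed C–H insertion, C3 from the chelated (and thermodynamically trans) ketol shift, and both C4 centres from attack anti to the neighbouring 3-hydroxyl.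
- Feature that makes the ring expansion possible: in ring C of the middle unit C3 bears a hydroxyl and C4 is benzylic to the phloroglucinol ring A. The O1–C2–C3(OH)–C4(=O) ketol of the flavanonol is therefore the conjugated, stable partner of a tertiary carbinol/aldehyde pair on a five-membered ring O1–C2–C(OH)(CHO)–C4a–C8a.

Key step: step 13

Remarks and assumptions:
- DBB = 3,4-bis(benzyloxy)benzyl. The DBB ether that undergoes C–H insertion becomes ring B; the other two serve as hydrogenolysable protecting groups of O5 and O7.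
- Step 6 takes up three molecules of 9, one for each phenol. One is entered as the reactant and the two further ones under the reagents that add atoms.
- The Rh2(PTTL)4 enantiomer that furnishes the (2S,3R) ester 16 is the one used.
- The secondary 3-hydroxyls are left free in both interflavan couplings.

**Route**

Step 1
Reactants: 1 (+)-catechin
Product: 2 5,7,3',4'-tetra-O-benzyl-(+)-catechin
Conditions: BnBr (4.4 equiv), K2CO3, DMF, 0 °C → rt
Reagents that add atoms: benzyl bromide, BrCc1ccccc1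
Why: Williamson etherification of the four phenols; the secondary 3-hydroxyl is not deprotonated by carbonate and stays free.

Step 2
Reactants: 2 5,7,3',4'-tetra-O-benzyl-(+)-catechin
Product: 3 8-bromo-5,7,3',4'-tetra-O-benzyl-(+)-catechin
Conditions: NBS (1.0 equiv), CH2Cl2, −78 °C → rt
Reagents that add atoms: N-bromosuccinimide, O=C1CCC(=O)N1Br
Why: Electrophilic aromatic bromination at C8, the more accessible of the two ring A positions (next to O1, not between two benzyloxy groups); the bromine caps C8 so that later substitution can occur only at C6.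

Step 3
Reactants: 4 (−)-epicatechin
Product: 5 5,7,3',4'-tetra-O-benzyl-(−)-epicatechin
Conditions: BnBr (4.4 equiv), K2CO3, DMF, 0 °C → rt
Reagents that add atoms: benzyl bromide, BrCc1ccccc1
Why: Williamson etherification of the phenols under mild carbonate conditions, which should leave C2 and the free 3-hydroxyl untouched.

Step 4
Reactants: 5 5,7,3',4'-tetra-O-benzyl-(−)-epicatechin
Product: 6 (2R,3R,4S)-4-(2-ethoxyethoxy)-5,7,3',4'-tetra-O-benzylepicatechin (4β ether, trans to the 3-hydroxyl)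
Conditions: DDQ (2 equiv), 2-ethoxyethanol (5 equiv), CH2Cl2, rt
Reagents that add atoms: 2-ethoxyethanol, CCOCCO
Why: Benzylic oxidation by hydride abstraction at C4 (assisted by ring A) and capture of the cation by the alcohol anti to the 3-hydroxyl, which sets the 4β ether.

Step 5
Reactants: 6 (2R,3R,4S)-4-(2-ethoxyethoxy)-5,7,3',4'-tetra-O-benzylepicatechin
Product: 7 (2R,3R,4S)-6,8-dibromo-4-(2-ethoxyethoxy)-5,7,3',4'-tetra-O-benzylepicatechin
Conditions: NBS (2.2 equiv), CH2Cl2, −78 °C → rt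
Reagents that add atoms: N-bromosuccinimide, O=C1CCC(=O)N1Br
Why: Twofold electrophilic bromination of ring A, far more reactive than the catechol-type rings; with C6 and C8 both capped this electrophile cannot condense with itself.

Step 6
Reactants: 8 1,3,5-triacetoxybenzene; 9 3,4-bis(benzyloxy)benzyl chloride (DBB-Cl)
Product: 10 1,3,5-tris(DBB-oxy)benzene
Conditions: 9 (3.3 equiv in all), NaH (6.6 equiv), DMF, then H2O (3.3 equiv) added slowly, 0 °C → rt
Reagents that add atoms: 3,4-bis(benzyloxy)benzyl chloride (DBB-Cl), ClCc1ccc(OCc2ccccc2)c(OCc2ccccc2)c1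
Why: The acetates are cleaved in the flask by the hydroxide formed from NaH and water, and each phenoxide is alkylated by 9 as it forms (threefold Williamson etherification), which should favour O- over C-alkylation of phloroglucinol.

Step 7
Reactants: 10 1,3,5-tris(DBB-oxy)benzene
Product: 11 2-bromo-1,3,5-tris(DBB-oxy)benzene
Conditions: NBS (1.0 equiv), CH2Cl2, −78 °C → 0 °C
Reagents that add atoms: N-bromosuccinimide, O=C1CCC(=O)N1Br
Why: Electrophilic bromination of the tri-oxygenated core, the most electron-rich ring; its three free positions are equivalent, so one monobromide should result.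

Step 8
Reactants: 11 2-bromo-1,3,5-tris(DBB-oxy)benzene
Product: 13 methyl 2-oxo-2-[2,4,6-tris(DBB-oxy)phenyl]acetate, via aryllithium 12 (not isolated)
Conditions: n-BuLi (1.05 equiv), THF, −78 °C; then addition to dimethyl oxalate (3 equiv), THF, −78 °C
Reagents that add atoms: dimethyl oxalate, COC(=O)C(=O)OC
Why: Bromine–lithium exchange followed by acylation with the oxalate diester; low temperature and inverse addition should suppress benzylic metalation, Wittig rearrangement and double addition.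

Step 9
Reactants: 13 methyl 2-oxo-2-[2,4,6-tris(DBB-oxy)phenyl]acetate
Product: 15 methyl 2-diazo-2-[2,4,6-tris(DBB-oxy)phenyl]acetate, via tosylhydrazone 14 (not isolated)
Conditions: TsNHNH2 (1.1 equiv), MeOH/PhMe, 60 °C; then DBU (1.5 equiv), CH2Cl2, rt
Reagents that add atoms: p-toluenesulfonyl hydrazide, Cc1ccc(cc1)S(=O)(=O)NN
Why: Condensation of the activated keto ester to the tosylhydrazone and base-induced loss of sulfinate (Bamford–Stevens-type diazo formation) gives the donor/acceptor diazo ester.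

Step 10
Reactants: 15 methyl 2-diazo-2-[2,4,6-tris(DBB-oxy)phenyl]acetate
Product: 16 methyl (2S,3R)-2-[3,4-bis(benzyloxy)phenyl]-4,6-bis(DBB-oxy)-2,3-dihydrobenzofuran-3-carboxylate (2-aryl and ester cis)
Conditions: Rh2(PTTL)4 (1 mol %, the enantiomer that delivers (2S,3R)-16), PhMe, −60 °C
Reagents that add atoms: none
Why: Intramolecular 1,5 C–H insertion of the rhodium carbenoid into an ortho O–CH2Ar group closes the five-membered ring; the chiral carboxylate catalyst sets C2 and gives the cis ester kinetically, and the two ortho DBB ethers are homotopic so only one constitution can form.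

Step 11
Reactants: 16 methyl (2S,3R)-2-[3,4-bis(benzyloxy)phenyl]-4,6-bis(DBB-oxy)-2,3-dihydrobenzofuran-3-carboxylate
Product: 18 methyl (2R,3S)-2-[3,4-bis(benzyloxy)phenyl]-4,6-bis(DBB-oxy)-3-hydroxy-2,3-dihydrobenzofuran-3-carboxylate (hydroxyl trans to the 2-aryl group), via potassium enolate 17 (not isolated)
Conditions: KN(SiMe3)2 (1.1 equiv), THF, −78 °C; then 2-(phenylsulfonyl)-3-phenyloxaziridine (1.3 equiv), −78 °C
Reagents that add atoms: 2-(phenylsulfonyl)-3-phenyloxaziridine, O=S(=O)(c1ccccc1)N1OC1c1ccccc1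
Why: Enolate hydroxylation with an N-sulfonyloxaziridine, the oxidant approaching anti to the 2-aryl group; C2 is untouched, the ring C–O bond lies orthogonal to the enolate π system so β-elimination should not occur, and the C3 configuration is of no consequence because C3 becomes a carbonyl carbon in step 13.

Step 12
Reactants: 18 methyl (2R,3S)-2-[3,4-bis(benzyloxy)phenyl]-4,6-bis(DBB-oxy)-3-hydroxy-2,3-dihydrobenzofuran-3-carboxylate
Product: 19 (2R,3S)-2-[3,4-bis(benzyloxy)phenyl]-4,6-bis(DBB-oxy)-3-hydroxy-2,3-dihydrobenzofuran-3-carbaldehyde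
Conditions: i-Bu2AlH (2.5 equiv), CH2Cl2, −78 °C; aq. potassium sodium tartrate
Reagents that add atoms: none
Why: Partial reduction of the α-hydroxy ester; the tetrahedral aluminium hemiacetal, chelated by the neighbouring alkoxide, should survive at −78 °C until work-up, and the aldehyde has no α-hydrogen and cannot epimerize.

Step 13
Reactants: 19 (2R,3S)-2-[3,4-bis(benzyloxy)phenyl]-4,6-bis(DBB-oxy)-3-hydroxy-2,3-dihydrobenzofuran-3-carbaldehyde
Product: 20 (2R,3R)-2-[3,4-bis(benzyloxy)phenyl]-5,7-bis(DBB-oxy)-3-hydroxychroman-4-one (2,3-trans flavanonol)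
Conditions: Sc(OTf)3 (10 mol %), 4 Å MS, CH2Cl2, −20 °C → rt
Reagents that add atoms: none
Why: Sc(OTf)3 chelates the tertiary hydroxyl and the formyl oxygen of 19, and the ring bond C3–C2 shifts to the formyl carbon while the carbinol carbon becomes the ketone, so the five-membered ring grows to the six-membered ring C of the flavanonol. The closest known type is the α-ketol (acyloin) rearrangement of cyclic tertiary α-hydroxy aldehydes and ketones with ring enlargement, as in the D-homo annulation of 17-hydroxy-20-oxo steroids and the conversion of 1-hydroxycycloalkanecarbaldehydes into 2-hydroxycycloalkanones. Ring C is not closed by a cyclization but by a suprafacial 1,2-shift of C2 from the carbinol carbon to the formyl carbon, that is a one-carbon ring expansion of the dihydrofuran. C2 migrates with retention and so keeps the configuration set in step 10, while the new carbinol centre C3 is set trans to the 2-aryl group by the syn-periplanar chelate (new hydroxyl pseudo-equatorial) and, being next to the ketone, is also the thermodynamic epimer. The step needs migration of a ring bond and a ketol equilibrium on the product side: if the aryl carbon migrates instead of C2 the tautomeric 4-hydroxy-3-one results, which the same catalyst should carry to 20 by a 1,2-hydride ketol shift, and the change from an aldehyde to an aryl ketone conjugated with the trioxygenated ring A, together with relief of the five-membered ring, secures the direction. The aldehyde has no α-hydrogen, so neither enolization nor β-elimination of the ring oxygen can compete.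

Step 14
Reactants: 20 (2R,3R)-2-[3,4-bis(benzyloxy)phenyl]-5,7-bis(DBB-oxy)-3-hydroxychroman-4-one
Product: 21 (2R,3S,4R)-2-[3,4-bis(benzyloxy)phenyl]-5,7-bis(DBB-oxy)chromane-3,4-diol (2,3-trans-3,4-trans)
Conditions: NaBH4, THF/EtOH, 0 °C
Reagents that add atoms: none
Why: Hydride reduction of the 3-hydroxyflavanone should give mainly the 3,4-trans diol; the C4 configuration is immaterial because C4 is ionized in step 16.

Step 15
Reactants: 21 (2R,3S,4R)-2-[3,4-bis(benzyloxy)phenyl]-5,7-bis(DBB-oxy)chromane-3,4-diol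
Product: 22 (2R,3S,4R)-8-bromo-2-[3,4-bis(benzyloxy)phenyl]-5,7-bis(DBB-oxy)chromane-3,4-diol
Conditions: NBS (1.0 equiv), CH2Cl2, −78 °C → −20 °C
Reagents that add atoms: N-bromosuccinimide, O=C1CCC(=O)N1Br
Why: Electrophilic bromination of ring A at C8 (flanked by O1 and one ether) and not at C6 (between two benzylic ethers), as with benzylated catechin; the cap prevents self-condensation through C8 and later leaves C6 as the only site for the upper unit.

Step 16
Reactants: 22 (2R,3S,4R)-8-bromo-2-[3,4-bis(benzyloxy)phenyl]-5,7-bis(DBB-oxy)chromane-3,4-diol; 3 8-bromo-5,7,3',4'-tetra-O-benzyl-(+)-catechin (4 equiv)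
Product: 23 8-bromo-3',4'-di-O-benzyl-5,7-di-O-DBB-catechin-(4α→6)-8-bromo-5,7,3',4'-tetra-O-benzylcatechin
Conditions: TMSOTf (0.2 equiv), 4 Å MS, CH2Cl2, −78 °C → −40 °C; Et3N quench
Reagents that add atoms: none
Why: Friedel–Crafts-type flavan-3,4-diol condensation: the doubly activated benzylic 4-hydroxyl ionizes to the flavan-4-yl cation, which C6 of 3 (C8 capped) attacks anti to the 3-hydroxyl to set the 3,4-trans (4α) bond; the excess of 3 suppresses self-condensation through C6 of 22.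

Step 17
Reactants: 23 8-bromo-3',4'-di-O-benzyl-5,7-di-O-DBB-catechin-(4α→6)-8-bromo-5,7,3',4'-tetra-O-benzylcatechin; 7 (2R,3R,4S)-6,8-dibromo-4-(2-ethoxyethoxy)-5,7,3',4'-tetra-O-benzylepicatechin (1.5 equiv)
Product: 24 6,8-dibromo-5,7,3',4'-tetra-O-benzylepicatechin-(4β→6)-8-bromo-3',4'-di-O-benzyl-5,7-di-O-DBB-catechin-(4α→6)-8-bromo-5,7,3',4'-tetra-O-benzylcatechin
Conditions: TMSOTf (0.3 equiv), 4 Å MS, CH2Cl2, −78 °C → −30 °C; Et3N quench
Reagents that add atoms: none
Why: Lewis-acid ionization of the C4 ether of 7 gives the 2,3-cis flavan-4-yl cation; the only free nucleophilic ring A carbon in 23 is C6 of the middle unit, which attacks anti to the 3-hydroxyl to set the 4β bond (Friedel–Crafts-type interflavan coupling with bromine caps).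

Step 18
Reactants: 24 6,8-dibromo-5,7,3',4'-tetra-O-benzylepicatechin-(4β→6)-8-bromo-3',4'-di-O-benzyl-5,7-di-O-DBB-catechin-(4α→6)-8-bromo-5,7,3',4'-tetra-O-benzylcatechin
Product: 25 epicatechin-(4β→6)-catechin-(4α→6)-catechin (target)
Conditions: H2 (1 atm), Pd(OH)2/C, Et3N (6 equiv), THF/MeOH/H2O, rt
Reagents that add atoms: none
Why: Hydrogenolysis of all benzylic C–O bonds (the two DBB ethers leave as 4-methylcatechol) and hydrodebromination of the four aryl bromides, with Et3N taking up HBr; no stereocentre is touched.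

**Compound list**

1 | (+)-catechin, (2R,3S)-2-(3,4-dihydroxyphenyl)chromane-3,5,7-triol | c1c(O)cc2c(c1O)C[C@H](O)[C@@H](c5ccc(O)c(O)c5)O2 | starting material
2 | 5,7,3',4'-tetra-O-benzyl-(+)-catechin | c1c(OCc6ccccc6)cc2c(c1OCc6ccccc6)C[C@H](O)[C@@H](c5ccc(OCc6ccccc6)c(OCc6ccccc6)c5)O2 | intermediate
3 | 8-bromo-5,7,3',4'-tetra-O-benzyl-(+)-catechin | c1c(OCc6ccccc6)c(Br)c2c(c1OCc6ccccc6)C[C@H](O)[C@@H](c5ccc(OCc6ccccc6)c(OCc6ccccc6)c5)O2 | intermediate
4 | (−)-epicatechin, (2R,3R)-2-(3,4-dihydroxyphenyl)chromane-3,5,7-triol | Oc1cc(O)c2c(c1)O[C@H](c5ccc(O)c(O)c5)[C@H](O)C2 | starting material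
5 | 5,7,3',4'-tetra-O-benzyl-(−)-epicatechin | O(Cc6ccccc6)c1cc(OCc6ccccc6)c2c(c1)O[C@H](c5ccc(OCc6ccccc6)c(OCc6ccccc6)c5)[C@H](O)C2 | intermediate
6 | (2R,3R,4S)-4-(2-ethoxyethoxy)-5,7,3',4'-tetra-O-benzylepicatechin | O(Cc6ccccc6)c1cc(OCc6ccccc6)c2c(c1)O[C@H](c5ccc(OCc6ccccc6)c(OCc6ccccc6)c5)[C@H](O)[C@H]2OCCOCC | intermediate
7 | (2R,3R,4S)-6,8-dibromo-4-(2-ethoxyethoxy)-5,7,3',4'-tetra-O-benzylepicatechin | O(Cc6ccccc6)c1c(Br)c(OCc6ccccc6)c2c(c1Br)O[C@H](c5ccc(OCc6ccccc6)c(OCc6ccccc6)c5)[C@H](O)[C@H]2OCCOCC | intermediate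
8 | 1,3,5-triacetoxybenzene (phloroglucinol triacetate) | CC(=O)Oc1cc(OC(C)=O)cc(OC(C)=O)c1 | starting material
9 | 3,4-bis(benzyloxy)benzyl chloride (DBB-Cl) | ClCc1ccc(OCc2ccccc2)c(OCc2ccccc2)c1 | starting material
10 | 1,3,5-tris(DBB-oxy)benzene | c1(OCc7ccc(OCc6ccccc6)c(OCc6ccccc6)c7)cc(OCc7ccc(OCc6ccccc6)c(OCc6ccccc6)c7)cc(OCc7ccc(OCc6ccccc6)c(OCc6ccccc6)c7)c1 | intermediate
11 | 2-bromo-1,3,5-tris(DBB-oxy)benzene | Brc1c(OCc7ccc(OCc6ccccc6)c(OCc6ccccc6)c7)cc(OCc7ccc(OCc6ccccc6)c(OCc6ccccc6)c7)cc1OCc7ccc(OCc6ccccc6)c(OCc6ccccc6)c7 | intermediate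
12 | 2,4,6-tris(DBB-oxy)phenyllithium | [Li]c1c(OCc7ccc(OCc6ccccc6)c(OCc6ccccc6)c7)cc(OCc7ccc(OCc6ccccc6)c(OCc6ccccc6)c7)cc1OCc7ccc(OCc6ccccc6)c(OCc6ccccc6)c7 | intermediate
13 | methyl 2-oxo-2-[2,4,6-tris(DBB-oxy)phenyl]acetate | COC(=O)C(=O)c1c(OCc7ccc(OCc6ccccc6)c(OCc6ccccc6)c7)cc(OCc7ccc(OCc6ccccc6)c(OCc6ccccc6)c7)cc1OCc7ccc(OCc6ccccc6)c(OCc6ccccc6)c7 | intermediate
14 | methyl 2-(tosylhydrazono)-2-[2,4,6-tris(DBB-oxy)phenyl]acetate | COC(=O)C(=NNS(=O)(=O)c8ccc(C)cc8)c1c(OCc7ccc(OCc6ccccc6)c(OCc6ccccc6)c7)cc(OCc7ccc(OCc6ccccc6)c(OCc6ccccc6)c7)cc1OCc7ccc(OCc6ccccc6)c(OCc6ccccc6)c7 | intermediate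
15 | methyl 2-diazo-2-[2,4,6-tris(DBB-oxy)phenyl]acetate | COC(=O)C(=[N+]=[N-])c1c(OCc7ccc(OCc6ccccc6)c(OCc6ccccc6)c7)cc(OCc7ccc(OCc6ccccc6)c(OCc6ccccc6)c7)cc1OCc7ccc(OCc6ccccc6)c(OCc6ccccc6)c7 | intermediate
16 | methyl (2S,3R)-2-[3,4-bis(benzyloxy)phenyl]-4,6-bis(DBB-oxy)-2,3-dihydrobenzofuran-3-carboxylate (cis) | c1c(OCc7ccc(OCc6ccccc6)c(OCc6ccccc6)c7)cc2c(c1OCc7ccc(OCc6ccccc6)c(OCc6ccccc6)c7)[C@@H](C(=O)OC)[C@@H](c5ccc(OCc6ccccc6)c(OCc6ccccc6)c5)O2 | intermediate
17 | potassium ester enolate of 16 | c1c(OCc7ccc(OCc6ccccc6)c(OCc6ccccc6)c7)cc2c(c1OCc7ccc(OCc6ccccc6)c(OCc6ccccc6)c7)C(=C([O-])OC)[C@@H](c5ccc(OCc6ccccc6)c(OCc6ccccc6)c5)O2.[K+] | intermediate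
18 | methyl (2R,3S)-2-[3,4-bis(benzyloxy)phenyl]-4,6-bis(DBB-oxy)-3-hydroxy-2,3-dihydrobenzofuran-3-carboxylate | c1c(OCc7ccc(OCc6ccccc6)c(OCc6ccccc6)c7)cc2c(c1OCc7ccc(OCc6ccccc6)c(OCc6ccccc6)c7)[C@@](O)(C(=O)OC)[C@@H](c5ccc(OCc6ccccc6)c(OCc6ccccc6)c5)O2 | intermediate
19 | (2R,3S)-2-[3,4-bis(benzyloxy)phenyl]-4,6-bis(DBB-oxy)-3-hydroxy-2,3-dihydrobenzofuran-3-carbaldehyde | c1c(OCc7ccc(OCc6ccccc6)c(OCc6ccccc6)c7)cc2c(c1OCc7ccc(OCc6ccccc6)c(OCc6ccccc6)c7)[C@@](O)(C=O)[C@@H](c5ccc(OCc6ccccc6)c(OCc6ccccc6)c5)O2 | intermediate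
20 | (2R,3R)-2-[3,4-bis(benzyloxy)phenyl]-5,7-bis(DBB-oxy)-3-hydroxychroman-4-one | c1c(OCc7ccc(OCc6ccccc6)c(OCc6ccccc6)c7)cc2c(c1OCc7ccc(OCc6ccccc6)c(OCc6ccccc6)c7)C(=O)[C@H](O)[C@@H](c5ccc(OCc6ccccc6)c(OCc6ccccc6)c5)O2 | intermediate
21 | (2R,3S,4R)-2-[3,4-bis(benzyloxy)phenyl]-5,7-bis(DBB-oxy)chromane-3,4-diol | c1c(OCc7ccc(OCc6ccccc6)c(OCc6ccccc6)c7)cc2c(c1OCc7ccc(OCc6ccccc6)c(OCc6ccccc6)c7)[C@@H](O)[C@H](O)[C@@H](c5ccc(OCc6ccccc6)c(OCc6ccccc6)c5)O2 | intermediate
22 | (2R,3S,4R)-8-bromo-2-[3,4-bis(benzyloxy)phenyl]-5,7-bis(DBB-oxy)chromane-3,4-diol | c1c(OCc7ccc(OCc6ccccc6)c(OCc6ccccc6)c7)c(Br)c2c(c1OCc7ccc(OCc6ccccc6)c(OCc6ccccc6)c7)[C@@H](O)[C@H](O)[C@@H](c5ccc(OCc6ccccc6)c(OCc6ccccc6)c5)O2 | intermediate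
23 | 8-bromo-3',4'-di-O-benzyl-5,7-di-O-DBB-catechin-(4α→6)-8-bromo-5,7,3',4'-tetra-O-benzylcatechin | c1c(OCc7ccc(OCc6ccccc6)c(OCc6ccccc6)c7)c(Br)c2c(c1OCc7ccc(OCc6ccccc6)c(OCc6ccccc6)c7)[C@@H](c1c(OCc6ccccc6)c(Br)c3c(c1OCc6ccccc6)C[C@H](O)[C@@H](c5ccc(OCc6ccccc6)c(OCc6ccccc6)c5)O3)[C@H](O)[C@@H](c5ccc(OCc6ccccc6)c(OCc6ccccc6)c5)O2 | intermediate
24 | 6,8-dibromo-5,7,3',4'-tetra-O-benzylepicatechin-(4β→6)-8-bromo-3',4'-di-O-benzyl-5,7-di-O-DBB-catechin-(4α→6)-8-bromo-5,7,3',4'-tetra-O-benzylcatechin | O(Cc6ccccc6)c1c(Br)c(OCc6ccccc6)c2c(c1Br)O[C@H](c5ccc(OCc6ccccc6)c(OCc6ccccc6)c5)[C@H](O)[C@H]2c1c(OCc7ccc(OCc6ccccc6)c(OCc6ccccc6)c7)c(Br)c2c(c1OCc7ccc(OCc6ccccc6)c(OCc6ccccc6)c7)[C@@H](c1c(OCc6ccccc6)c(Br)c3c(c1OCc6ccccc6)C[C@H](O)[C@@H](c5ccc(OCc6ccccc6)c(OCc6ccccc6)c5)O3)[C@H](O)[C@@H](c5ccc(OCc6ccccc6)c(OCc6ccccc6)c5)O2 | intermediate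
25 | epicatechin-(4β→6)-catechin-(4α→6)-catechin | Oc1cc(O)c2c(c1)O[C@H](c1ccc(O)c(O)c1)[C@H](O)[C@H]2c1c(O)cc2c(c1O)[C@@H](c1c(O)cc3c(c1O)C[C@H](O)[C@@H](c1ccc(O)c(O)c1)O3)[C@H](O)[C@@H](c1ccc(O)c(O)c1)O2 | target

**Step count**

Total: 18 steps. Longest linear sequence: 13 steps (steps 6 to 18).

**Steps most likely to fail**

Step 13 (ring expansion). The migrating C2 is an α-aryloxy benzylic carbon, so the shift may become stepwise: ionization to an oxocarbenium ion and an enediolate that recombine without memory of configuration. Alternatively the ketol tautomer with its ketone at C3 may enolize towards C2. Either process would erode the enantiomeric purity of the middle unit, and the Lewis acid may also cleave the acid-labile DBB ethers. The fallback gives up the de novo ring and takes the middle unit from the chiral pool, joined by bromine-capped Friedel–Crafts couplings of the same kind as steps 16 and 17. It sets out from 3. Oxidation with DDQ in the presence of 2-ethoxyethanol (CH2Cl2, rt) should give (2R,3S,4S)-8-bromo-4-(2-ethoxyethoxy)-5,7,3',4'-tetra-O-benzylcatechin F1 (either C4 epimer serves). F1 and an excess of 3 with TMSOTf (CH2Cl2, −78 °C) should give 8-bromo-5,7,3',4'-tetra-O-benzylcatechin-(4α→6)-8-bromo-5,7,3',4'-tetra-O-benzylcatechin F2. F2 and 7 under the conditions of step 17 should give 6,8-dibromo-5,7,3',4'-tetra-O-benzylepicatechin-(4β→6)-8-bromo-5,7,3',4'-tetra-O-benzylcatechin-(4α→6)-8-bromo-5,7,3',4'-tetra-O-benzylcatechin F3. Hydrogenolysis of F3 under the conditions of step 18 gives 25, where the fallback comes back to the route.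

Step 17 (second interflavan bond). C6 of the middle unit in 23 lies between two bulky ethers and is deactivated by the bromine at C8. Substitution may therefore be slower than decomposition of the cation from 7 or than acid cleavage of the DBB ethers. The fallback changes the class of electrophile and the way it is ionized: a 4-sulfanylflavan is activated by a thiophilic silver salt under non-acidic conditions. It sets out from 7. Exchange with benzyl mercaptan (BF3·OEt2, CH2Cl2, −78 °C) should give 6,8-dibromo-4β-(benzylsulfanyl)-5,7,3',4'-tetra-O-benzyl-(−)-epicatechin F4. F4 and 23 with AgBF4 (THF, 0 °C → rt) should give 24, where the fallback comes back to the route.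

Step 10 (carbene C–H insertion). Both ortho positions of the aryldiazoacetate are substituted, so the carbenoid may insert with low enantioselectivity. It may also be diverted to attack on the electron-rich benzyl rings or to oxonium ylide formation. The fallback closes the dihydrofuran photochemically, without a carbene, and accepts a resolution. It sets out from keto ester 13. Norrish–Yang photocyclization (hν 350 nm, benzene, rt; 1,6-hydrogen transfer from an ortho O–CH2 group to the excited ketone, then coupling of the 1,5-biradical) should give directly racemic methyl 2-[3,4-bis(benzyloxy)phenyl]-4,6-bis(DBB-oxy)-3-hydroxy-2,3-dihydrobenzofuran-3-carboxylate F5 as a mixture of C3 epimers. i-Bu2AlH as in step 12 should give racemic 2-[3,4-bis(benzyloxy)phenyl]-4,6-bis(DBB-oxy)-3-hydroxy-2,3-dihydrobenzofuran-3-carbaldehyde F6. Sc(OTf)3 as in step 13 should give the racemic trans flavanonol, because C3 of F6 becomes the carbonyl carbon; that is 20 together with its enantiomer (2S,3S)-2-[3,4-bis(benzyloxy)phenyl]-5,7-bis(DBB-oxy)-3-hydroxychroman-4-one F7. Chromatography on a chiral stationary phase separates 20 from F7, and the fallback comes back to the route at 20.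

Further compounds
F1 | step 13 | (2R,3S,4S)-8-bromo-4-(2-ethoxyethoxy)-5,7,3',4'-tetra-O-benzylcatechin | c1c(OCc6ccccc6)c(Br)c2c(c1OCc6ccccc6)[C@H](OCCOCC)[C@H](O)[C@@H](c5ccc(OCc6ccccc6)c(OCc6ccccc6)c5)O2
F2 | step 13 | 8-bromo-5,7,3',4'-tetra-O-benzylcatechin-(4α→6)-8-bromo-5,7,3',4'-tetra-O-benzylcatechin | c1c(OCc6ccccc6)c(Br)c2c(c1OCc6ccccc6)[C@@H](c1c(OCc6ccccc6)c(Br)c3c(c1OCc6ccccc6)C[C@H](O)[C@@H](c5ccc(OCc6ccccc6)c(OCc6ccccc6)c5)O3)[C@H](O)[C@@H](c5ccc(OCc6ccccc6)c(OCc6ccccc6)c5)O2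
F3 | step 13 | 6,8-dibromo-5,7,3',4'-tetra-O-benzylepicatechin-(4β→6)-8-bromo-5,7,3',4'-tetra-O-benzylcatechin-(4α→6)-8-bromo-5,7,3',4'-tetra-O-benzylcatechin | O(Cc6ccccc6)c1c(Br)c(OCc6ccccc6)c2c(c1Br)O[C@H](c5ccc(OCc6ccccc6)c(OCc6ccccc6)c5)[C@H](O)[C@H]2c1c(OCc6ccccc6)c(Br)c2c(c1OCc6ccccc6)[C@@H](c1c(OCc6ccccc6)c(Br)c3c(c1OCc6ccccc6)C[C@H](O)[C@@H](c5ccc(OCc6ccccc6)c(OCc6ccccc6)c5)O3)[C@H](O)[C@@H](c5ccc(OCc6ccccc6)c(OCc6ccccc6)c5)O2
F4 | step 17 | 6,8-dibromo-4β-(benzylsulfanyl)-5,7,3',4'-tetra-O-benzyl-(−)-epicatechin | O(Cc6ccccc6)c1c(Br)c(OCc6ccccc6)c2c(c1Br)O[C@H](c5ccc(OCc6ccccc6)c(OCc6ccccc6)c5)[C@H](O)[C@H]2SCc6ccccc6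
F5 | step 10 | racemic methyl 2-[3,4-bis(benzyloxy)phenyl]-4,6-bis(DBB-oxy)-3-hydroxy-2,3-dihydrobenzofuran-3-carboxylate, both C3 epimers | c1c(OCc7ccc(OCc6ccccc6)c(OCc6ccccc6)c7)cc2c(c1OCc7ccc(OCc6ccccc6)c(OCc6ccccc6)c7)C(O)(C(=O)OC)C(c5ccc(OCc6ccccc6)c(OCc6ccccc6)c5)O2
F6 | step 10 | racemic 2-[3,4-bis(benzyloxy)phenyl]-4,6-bis(DBB-oxy)-3-hydroxy-2,3-dihydrobenzofuran-3-carbaldehyde, both C3 epimers | c1c(OCc7ccc(OCc6ccccc6)c(OCc6ccccc6)c7)cc2c(c1OCc7ccc(OCc6ccccc6)c(OCc6ccccc6)c7)C(O)(C=O)C(c5ccc(OCc6ccccc6)c(OCc6ccccc6)c5)O2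
F7 | step 10 | (2S,3S)-2-[3,4-bis(benzyloxy)phenyl]-5,7-bis(DBB-oxy)-3-hydroxychroman-4-one | c1c(OCc7ccc(OCc6ccccc6)c(OCc6ccccc6)c7)cc2c(c1OCc7ccc(OCc6ccccc6)c(OCc6ccccc6)c7)C(=O)[C@@H](O)[C@H](c5ccc(OCc6ccccc6)c(OCc6ccccc6)c5)O2
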